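With the ring numbered from the carbon bearing CH2OSO3H (C1), everything rests on disconnecting the C4–O bond of the aryl sulfate. An Elbs persulfate oxidation of the C3 phenolate forges that bond and delivers the new oxygen already sulfated, so the neighbouring C3 and C4 oxygens are told apart by their origin, without protecting groups. The step exploits the fact that C4 is the only C–H of the precursor's benzene ring and sits ortho to the free C3–OH. The precursor is 2,5,6-tribromo-3-hydroxybenzyl sulfate, built from an aminophenol ester whose C4 amino group steers three brominations into place and is then excised.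

Key step: step 6

Assumption: sulfate monoesters are drawn as free acids, as in the target, but are handled as sodium salts; only the final product is brought to the acid form, by cold ion exchange.

Step 1
Reactants: 1 methyl 4-amino-3-hydroxybenzoate; 2 bromine
Product: 3 methyl 4-amino-2,5,6-tribromo-3-hydroxybenzoate
Conditions: Br2 (3.2 equiv), NaOAc (3.5 equiv), AcOH/CH2Cl2, 0 °C to rt; aq Na2S2O3 quench
Reagents that add atoms: bromine (compound 2), BrBr
Why: Electrophilic aromatic bromination, in which the amino group activates C5 and the hydroxyl activates C2 and C6; these are the only three ring hydrogens, so exhaustive halogenation needs no regiocontrol, while the acetate buffer keeps the amine free and the ester tempers the oxidisability of the aminophenol.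

Step 2
Reactants: 3 methyl 4-amino-2,5,6-tribromo-3-hydroxybenzoate
Product: 5 methyl 2,5,6-tribromo-3-hydroxybenzoate, via arenediazonium hydrogen sulfate 4 (not isolated)
Conditions: NaNO2, conc. H2SO4/AcOH, 0–5 °C; then 50% aq H3PO2, Cu2O (cat.), 0 °C to rt
Reagents that add atoms: none
Why: Diazotisation with nitrosylsulfuric acid followed by hypophosphorous acid hydrodediazoniation (radical chain started by monovalent copper); the strongly acidic medium keeps the o-hydroxy diazonium ion protonated instead of letting it settle as the sluggish diazo-oxide, and the aryl radical should take hydrogen from H3PO2 faster than it can disturb the C–Br bonds.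

Step 3
Reactants: 5 methyl 2,5,6-tribromo-3-hydroxybenzoate
Product: 6 methyl 2,5,6-tribromo-3-(tert-butyldimethylsilyloxy)benzoate
Conditions: TBSCl, imidazole, DMF, rt
Reagents that add atoms: tert-butyldimethylsilyl chloride (TBSCl), CC(C)(C)[Si](C)(C)Cl
Why: Imidazole-promoted O-silylation of the acidic phenol, which masks it so that only the benzylic hydroxyl can be sulfated later and keeps an aluminium phenoxide out of the reduction.

Step 4
Reactants: 6 methyl 2,5,6-tribromo-3-(tert-butyldimethylsilyloxy)benzoate
Product: 7 [2,5,6-tribromo-3-(tert-butyldimethylsilyloxy)phenyl]methanol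
Conditions: iBu2AlH (DIBAL-H, 2.5 equiv), CH2Cl2, −78 to 0 °C; aq KNaC4H4O6 work-up
Reagents that add atoms: none
Why: Ester reduction with an electrophilic aluminium hydride, which binds the carbonyl oxygen and delivers hydride even between two ortho bromines and, unlike LiAlH4, has little tendency to reduce aryl bromides at or below 0 °C; the aryl silyl ether is inert to it.

Step 5
Reactants: 7 [2,5,6-tribromo-3-(tert-butyldimethylsilyloxy)phenyl]methanol; 8 sulfur trioxide pyridine complex
Product: 9 2,5,6-tribromo-3-(tert-butyldimethylsilyloxy)benzyl hydrogen sulfate (isolated as its sodium salt)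
Conditions: SO3·pyridine (3 equiv), pyridine, 0 °C to rt; aq NaHCO3; C18 desalting
Reagents that add atoms: sulfur trioxide pyridine complex (compound 8), [O-]S(=O)(=O)[n+]1ccccc1
Why: O-Sulfation of a primary alcohol by SO3 transfer from its pyridine complex; the benzylic hydroxyl is the only free OH, and the monoester is stable once held as its sodium salt at neutral to basic pH (any early loss of the silyl group in the bicarbonate work-up is harmless, since step 6 removes it anyway).

Step 6
Reactants: 9 2,5,6-tribromo-3-(tert-butyldimethylsilyloxy)benzyl hydrogen sulfate (sodium salt); 10 potassium peroxydisulfate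
Product: 12 2,5,6-tribromo-3-hydroxy-4-(sulfooxy)benzyl hydrogen sulfate, via 2,5,6-tribromo-3-hydroxybenzyl hydrogen sulfate 11 (not isolated)
Conditions: 2 M aq NaOH, rt, then Et2O wash; K2S2O8 (1.1 equiv) in water added over several hours at 0–10 °C, then rt, N2, dark; neutralise cold to pH 7, C18 chromatography; sulfonic acid cation-exchange resin (H+ form), 0 °C, lyophilise
Reagents that add atoms: potassium peroxydisulfate (compound 10), [K+].[K+].[O-]S(=O)(=O)OOS(=O)(=O)[O-]
Why: Hydroxide first cleaves the electron-poor aryl silyl ether to give the phenolate of 11; this ambident anion attacks a peroxide oxygen of peroxydisulfate through C4 with expulsion of sulfate, and the resulting 6-(sulfonatooxy)cyclohexa-2,4-dienone rearomatises by loss of the C4 proton, so the new C4 oxygen carries the sulfate and the C3 oxygen stays a free phenol. This is the Elbs persulfate oxidation in its ortho mode, known for phenols whose para position is blocked. No ring is closed and no stereocentre is created. The selectivity needed is attack at C4 rather than ipso attack at the brominated C2 and C6, and the substrate favours it because C4 is the only position whose adduct can aromatise by deprotonation; slow addition of a small excess of oxidant in the cold and dark should hold back radical and debrominating pathways. The benzylic sulfate should survive the alkali because the phenolate is meta to C1 and so cannot expel it through a quinone methide, and because the bromines at C2 and C6 shield the CH2 from hydroxide. The product has no ring C–H left for over-oxidation, and the usual acidic hydrolysis of the Elbs sulfate is deliberately omitted; the free acid should be kept cold and never concentrated warm.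

Compound list
1 | methyl 4-amino-3-hydroxybenzoate | COC(=O)c1ccc(N)c(O)c1 | starting material
2 | bromine | BrBr | starting material
3 | methyl 4-amino-2,5,6-tribromo-3-hydroxybenzoate | COC(=O)c1c(Br)c(O)c(N)c(Br)c1Br | intermediate
4 | methyl 2,5,6-tribromo-4-diazonio-3-hydroxybenzoate hydrogen sulfate (not isolated) | COC(=O)c1c(Br)c(O)c([N+]#N)c(Br)c1Br.OS(=O)(=O)[O-] | intermediate
5 | methyl 2,5,6-tribromo-3-hydroxybenzoate | COC(=O)c1c(Br)c(O)cc(Br)c1Br | intermediate
6 | methyl 2,5,6-tribromo-3-(tert-butyldimethylsilyloxy)benzoate | COC(=O)c1c(Br)c(O[Si](C)(C)C(C)(C)C)cc(Br)c1Br | intermediate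
7 | [2,5,6-tribromo-3-(tert-butyldimethylsilyloxy)phenyl]methanol | OCc1c(Br)c(O[Si](C)(C)C(C)(C)C)cc(Br)c1Br | intermediate
8 | sulfur trioxide pyridine complex | [O-]S(=O)(=O)[n+]1ccccc1 | starting material
9 | 2,5,6-tribromo-3-(tert-butyldimethylsilyloxy)benzyl hydrogen sulfate (handled as sodium salt) | O=S(=O)(O)OCc1c(Br)c(O[Si](C)(C)C(C)(C)C)cc(Br)c1Br | intermediate
10 | potassium peroxydisulfate | [K+].[K+].[O-]S(=O)(=O)OOS(=O)(=O)[O-] | starting material
11 | 2,5,6-tribromo-3-hydroxybenzyl hydrogen sulfate (present as phenolate and sulfate anion in alkali, not isolated) | O=S(=O)(O)OCc1c(Br)c(O)cc(Br)c1Br | intermediate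
12 | 2,5,6-tribromo-3-hydroxy-4-(sulfooxy)benzyl hydrogen sulfate (CNP0213554.0) | O=S(=O)(O)OCc1c(Br)c(O)c(OS(=O)(=O)O)c(Br)c1Br | target

Total step count: 6. Longest linear sequence: 6 steps (1 to 12).

Steps most likely to fail

Step 6. The oxidant may attack ipso at the brominated para carbon C6 with loss of bromide, the phenolate may be oxidised by radical paths to quinonoid and coupled material, or the crowded, deactivated phenolate may simply convert poorly. The fallback sets out from 3 and returns to the route at 12; it takes the C4 oxygen from the C4 nitrogen instead of from C–H oxidation, so the two oxygens stay distinct by origin.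
- The phenol of 3 is capped selectively with methanesulfonyl chloride (Et3N, CH2Cl2, 0 °C; the flanked, electron-poor aniline should not compete) to give methyl 4-amino-2,5,6-tribromo-3-(methylsulfonyloxy)benzoate F1.
- Diazotisation (NaNO2, H2SO4/AcOH, 0 °C) gives methyl 2,5,6-tribromo-4-diazonio-3-(methylsulfonyloxy)benzoate hydrogen sulfate F2, which can no longer collapse to a diazo-oxide.
- Hydroxydediazoniation with Cu2O in aqueous Cu(NO3)2 at rt (divalent copper traps the aryl radical) gives methyl 2,5,6-tribromo-4-hydroxy-3-(methylsulfonyloxy)benzoate F3.
- Reduction with iBu2AlH (CH2Cl2, −78 to 0 °C) gives 2,5,6-tribromo-4-hydroxy-3-(methylsulfonyloxy)benzyl alcohol F4.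
- Excess 8 in pyridine (rt to 40 °C) sulfates both free hydroxyls to give 2,5,6-tribromo-3-(methylsulfonyloxy)-4-(sulfooxy)benzyl hydrogen sulfate F5 (disodium salt).
- Aqueous NaOH at rt removes the mesyl group (a sulfonyl group, unlike an acyl group, should not wander between the catechol oxygens), and cold ion exchange gives 12.

Step 2. The o-hydroxy diazonium ion may lose its phenolic proton and settle as the diazo-oxide, which resists reduction and drifts into coupling or ring contraction. The fallback sets out from 3 and returns at 5.
- O-Methylation (MeI, K2CO3, acetone, rt) gives methyl 4-amino-2,5,6-tribromo-3-methoxybenzoate F6.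
- Aprotic deamination (tert-butyl nitrite, DMF, 60 °C; the aryl radical takes hydrogen from the solvent) gives methyl 2,5,6-tribromo-3-methoxybenzoate F7.
- BBr3 (CH2Cl2, −78 to 0 °C) cleaves the aryl methyl ether while the shielded methyl ester should persist, giving 5.

Step 1. Bromine may oxidise the electron-rich o-aminophenol (quinone imine formation and condensation) faster than it substitutes the ring, or substitution may stall before the crowded C2 position is filled. The fallback sets out from 1 and returns at 3.
- N-Acetylation (Ac2O, THF, rt) gives the oxidation-resistant methyl 4-acetamido-3-hydroxybenzoate F8.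
- Phenol-directed dibromination with 2 (2.1 equiv, AcOH, rt) gives methyl 4-acetamido-2,6-dibromo-3-hydroxybenzoate F9.
- Acid methanolysis (HCl, MeOH, reflux) gives methyl 4-amino-2,6-dibromo-3-hydroxybenzoate F10.
- One equivalent of 2 (AcOH, 0 °C) then fills C5 ortho to the freed amine, on a ring now too electron-poor to be oxidised easily, giving 3.

Further compounds
F1 | step 6 | methyl 4-amino-2,5,6-tribromo-3-(methylsulfonyloxy)benzoate | COC(=O)c1c(Br)c(OS(C)(=O)=O)c(N)c(Br)c1Br
F2 | step 6 | methyl 2,5,6-tribromo-4-diazonio-3-(methylsulfonyloxy)benzoate hydrogen sulfate | COC(=O)c1c(Br)c(OS(C)(=O)=O)c([N+]#N)c(Br)c1Br.OS(=O)(=O)[O-]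
F3 | step 6 | methyl 2,5,6-tribromo-4-hydroxy-3-(methylsulfonyloxy)benzoate | COC(=O)c1c(Br)c(OS(C)(=O)=O)c(O)c(Br)c1Br
F4 | step 6 | 2,5,6-tribromo-4-hydroxy-3-(methylsulfonyloxy)benzyl alcohol | OCc1c(Br)c(OS(C)(=O)=O)c(O)c(Br)c1Br
F5 | step 6 | 2,5,6-tribromo-3-(methylsulfonyloxy)-4-(sulfooxy)benzyl hydrogen sulfate | O=S(=O)(O)OCc1c(Br)c(OS(C)(=O)=O)c(OS(=O)(=O)O)c(Br)c1Br
F6 | step 2 | methyl 4-amino-2,5,6-tribromo-3-methoxybenzoate | COC(=O)c1c(Br)c(OC)c(N)c(Br)c1Br
F7 | step 2 | methyl 2,5,6-tribromo-3-methoxybenzoate | COC(=O)c1c(Br)c(OC)cc(Br)c1Br
F8 | step 1 | methyl 4-acetamido-3-hydroxybenzoate | COC(=O)c1ccc(NC(C)=O)c(O)c1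
F9 | step 1 | methyl 4-acetamido-2,6-dibromo-3-hydroxybenzoate | COC(=O)c1c(Br)c(O)c(NC(C)=O)cc1Br
F10 | step 1 | methyl 4-amino-2,6-dibromo-3-hydroxybenzoate | COC(=O)c1c(Br)c(O)c(N)cc1Br
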